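**Plan**

- Locants: the methylated flavone is unprimed; the apigenin unit is double-primed (rings A'' and C'') and its B ring triple-primed.
- Cuts, in retrosynthetic order: (1) O1''–C2'' and the C2''=C3'' unsaturation of ring C'', back to a 2',4',6'-trihydroxychalcone; (2) C4a''–C5'' of ring A'', back to an open cinnamoyl 3,5,7-triketo ester; (3) the bond between the cinnamoyl carbonyl and a triacetate unit; (4) the cinnamate C=C; (5) the C8–O–C4''' diaryl ether; (6) the C8–O bond, on a flavone taken from apigenin.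
- Enabling feature: ring A'' (C4a''–C8a'') is a phloroglucinol, oxygenated at C5'', C7'' and C8a'' and acylated by C4'' at C4a''. This is the 1,3,5-trioxygen pattern of a tetraketide folded by Claisen condensation.
- Forward: apigenin is methylated and hydroxylated at C8, the 8-phenol is arylated, and the aldehyde is extended to the cinnamic acid and then to the linear triketo ester. Ring A'' is closed next and ring C'' last.
- Stereochemistry: the target has no stereocentre. The E double bond of the chain is consumed in the last ring closure, and the transient flavanone centre is removed by dehydrogenation.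

Key step: step 6

Remark: the target has no stereocentre and no configurationally stable axis, so it is one achiral compound and no enantiocontrol is needed; polycarbonyl compounds are drawn as keto tautomers.

**Route**

Step 1
Reactants: 1 apigenin, 5,7-dihydroxy-2-(4-hydroxyphenyl)-4H-chromen-4-one
Product: 2 5-hydroxy-7-methoxy-2-(4-methoxyphenyl)-4H-chromen-4-one
Conditions: MeI (2.2 equiv), K2CO3 (2.5 equiv), acetone–DMF, 50 °C
Reagents that add atoms: methyl iodide, CI
Why: Williamson O-methylation takes the two free phenols at C7 and C4', while the 5-hydroxyl, hydrogen-bonded to the C4 carbonyl, should stay untouched when methyl iodide is limited to about two equivalents.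

Step 2
Reactants: 2 5-hydroxy-7-methoxy-2-(4-methoxyphenyl)-4H-chromen-4-one
Product: 4 5,8-dihydroxy-7-methoxy-2-(4-methoxyphenyl)-4H-chromen-4-one, via potassium aryl sulfate 3 (not isolated)
Conditions: K2S2O8 (1.3 equiv), aq. KOH, pyridine, 15–20 °C; then conc. HCl, Na2SO3 (cat.), 95 °C
Reagents that add atoms: potassium peroxydisulfate, [K+].[K+].[O-]S(=O)(=O)OOS(=O)(=O)[O-]
Why: Elbs persulfate oxidation, in which the 5-phenoxide is attacked by peroxydisulfate at its para carbon C8 and the aryl sulfate 3 is then hydrolysed by hot acid, the classical way from 5-hydroxyflavones to 5,8-dihydroxyflavones.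

Step 3
Reactants: 4 5,8-dihydroxy-7-methoxy-2-(4-methoxyphenyl)-4H-chromen-4-one; 5 4-fluorobenzaldehyde
Product: 6 4-{[5-hydroxy-7-methoxy-2-(4-methoxyphenyl)-4-oxo-4H-chromen-8-yl]oxy}benzaldehyde
Conditions: K2CO3 (1.5 equiv), DMF, 90 °C, Ar
Reagents that add atoms: none
Why: Nucleophilic aromatic substitution (SNAr) in which the free 8-phenoxide adds para to the formyl group and expels fluoride through a Meisenheimer complex, while the chelated 5-hydroxyl is a far weaker nucleophile, the same bias that allows selective 8-O-alkylation of 5,8-dihydroxyflavones.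

Step 4
Reactants: 6 4-{[5-hydroxy-7-methoxy-2-(4-methoxyphenyl)-4-oxo-4H-chromen-8-yl]oxy}benzaldehyde
Product: 7 (E)-3-(4-{[5-hydroxy-7-methoxy-2-(4-methoxyphenyl)-4-oxo-4H-chromen-8-yl]oxy}phenyl)prop-2-enoic acid
Conditions: CH2(CO2H)2 (3 equiv), pyridine, piperidine (cat.), 95 °C; then cold aq. HCl
Reagents that add atoms: malonic acid, O=C(O)CC(=O)O
Why: Knoevenagel–Doebner condensation with decarboxylation in hot pyridine should give the thermodynamically preferred E-cinnamic acid, and the flavone with its chelated phenol is inert to these mildly basic conditions.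

Step 5
Reactants: 7 (E)-3-(4-{[5-hydroxy-7-methoxy-2-(4-methoxyphenyl)-4-oxo-4H-chromen-8-yl]oxy}phenyl)prop-2-enoic acid; 8 methyl 3,5-dioxohexanoate
Product: 11 methyl (E)-9-(4-{[5-hydroxy-7-methoxy-2-(4-methoxyphenyl)-4-oxo-4H-chromen-8-yl]oxy}phenyl)-3,5,7-trioxonon-8-enoate, via acyl imidazolide 9 (not isolated), via trilithio trianion 10 (not isolated)
Conditions: 7, CDI (1.1 equiv), THF, rt; 8 (4.5 equiv), LDA (13.5 equiv), THF, 0 °C; combine at −78 → −20 °C; AcOH quench at −78 °C, cold pH 4 work-up, used crude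
Reagents that add atoms: none
Why: Claisen-type C-acylation of a polyketide polyanion, in which the terminal carbanion of 10 (formed last, hence most basic and most nucleophilic) attacks the hard imidazolide carbonyl of 9 in a 1,2 sense, while the excess of 10 absorbs the acidic protons of the phenol, the liberated imidazole and the product, and the resulting flavone 5-phenoxide makes that pyranone a poor electrophile.

Step 6
Reactants: 11 methyl (E)-9-(4-{[5-hydroxy-7-methoxy-2-(4-methoxyphenyl)-4-oxo-4H-chromen-8-yl]oxy}phenyl)-3,5,7-trioxonon-8-enoate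
Product: 12 (E)-3-(4-{[5-hydroxy-7-methoxy-2-(4-methoxyphenyl)-4-oxo-4H-chromen-8-yl]oxy}phenyl)-1-(2,4,6-trihydroxyphenyl)prop-2-en-1-one
Conditions: Mg(OMe)2 (6 equiv), MeOH–THF, 50 °C, N2; then ice-cold 1 M HCl
Reagents that add atoms: none
Why: Magnesium methoxide turns 11 into a magnesium-chelated polyenolate; its C6 carbon, lying between the C5 and C7 carbonyls, adds to the ester carbonyl C1, methoxide leaves, and the resulting 2-cinnamoylcyclohexane-1,3,5-trione enolizes to the aromatic phloroglucinol, which makes the sequence irreversible. The closest known reaction type is the base-mediated intramolecular Claisen (Dieckmann-type) cyclization of 3,5,7-triketo esters to acylphloroglucinols, the laboratory counterpart of the chalcone synthase folding. Ring A'' closes in a 6-exo-trig mode, the ester C=O lying outside the new six-membered ring, and the bond formed is C6–C1 of the chain, the later C4a''–C5''. No stereocentre is created and the E geometry of C8=C9 is carried through unchanged. The selectivity required is Claisen closure (C6 to C1) over aldol closure (C2 to C7, which would lead to a stilbene carboxylate); it is secured by the methyl ester at C1, which remains an acylating carbonyl under anhydrous alkoxide, by magnesium chelation of the 5,7-dicarbonyl unit, which makes C6 the nucleophile, and by the cinnamoyl conjugation that lowers the electrophilicity of C7. The flavone already present sits as its magnesium 5-phenoxide chelate, which protects C2 of that pyranone from methoxide.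

Step 7
Reactants: 12 (E)-3-(4-{[5-hydroxy-7-methoxy-2-(4-methoxyphenyl)-4-oxo-4H-chromen-8-yl]oxy}phenyl)-1-(2,4,6-trihydroxyphenyl)prop-2-en-1-one
Product: 14 8-[4-(5,7-dihydroxy-4-oxo-4H-chromen-2-yl)phenoxy]-5-hydroxy-7-methoxy-2-(4-methoxyphenyl)-4H-chromen-4-one, via flavanone 13 (not isolated)
Conditions: I2 (10 mol %), DMSO, 120 °C; aq. Na2S2O3 work-up
Reagents that add atoms: none
Why: Iodine-catalysed oxidative cyclization in DMSO, in which the 2'-hydroxychalcone closes by oxa-Michael addition to the racemic flavanone 13, which is iodinated at C3'' and loses HI to give the flavone while DMSO reoxidizes HI to iodine; naringenin-type flavanones with free 5,7-hydroxyls are dehydrogenated in this way, so any 13 already present in the material from step 6 is converted as well and its stereocentre disappears.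

**Compound list**

1 | apigenin, 5,7-dihydroxy-2-(4-hydroxyphenyl)-4H-chromen-4-one | O=c1cc(-c2ccc(O)cc2)oc2cc(O)cc(O)c12 | starting material
2 | 5-hydroxy-7-methoxy-2-(4-methoxyphenyl)-4H-chromen-4-one (apigenin 7,4'-dimethyl ether) | COc1ccc(-c2cc(=O)c3c(O)cc(OC)cc3o2)cc1 | intermediate
3 | potassium 5-hydroxy-7-methoxy-2-(4-methoxyphenyl)-4-oxo-4H-chromen-8-yl sulfate | COc1ccc(-c2cc(=O)c3c(O)cc(OC)c(OS(=O)(=O)[O-])c3o2)cc1.[K+] | intermediate
4 | 5,8-dihydroxy-7-methoxy-2-(4-methoxyphenyl)-4H-chromen-4-one | COc1ccc(-c2cc(=O)c3c(O)cc(OC)c(O)c3o2)cc1 | intermediate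
5 | 4-fluorobenzaldehyde | O=Cc1ccc(F)cc1 | starting material
6 | 4-{[5-hydroxy-7-methoxy-2-(4-methoxyphenyl)-4-oxo-4H-chromen-8-yl]oxy}benzaldehyde | COc1ccc(-c2cc(=O)c3c(O)cc(OC)c(Oc4ccc(C=O)cc4)c3o2)cc1 | intermediate
7 | (E)-3-(4-{[5-hydroxy-7-methoxy-2-(4-methoxyphenyl)-4-oxo-4H-chromen-8-yl]oxy}phenyl)prop-2-enoic acid | COc1ccc(-c2cc(=O)c3c(O)cc(OC)c(Oc4ccc(/C=C/C(=O)O)cc4)c3o2)cc1 | intermediate
8 | methyl 3,5-dioxohexanoate | COC(=O)CC(=O)CC(C)=O | starting material
9 | (E)-1-(1H-imidazol-1-yl)-3-(4-{[5-hydroxy-7-methoxy-2-(4-methoxyphenyl)-4-oxo-4H-chromen-8-yl]oxy}phenyl)prop-2-en-1-one (acyl imidazolide of 7) | COc1ccc(-c2cc(=O)c3c(O)cc(OC)c(Oc4ccc(/C=C/C(=O)n5ccnc5)cc4)c3o2)cc1 | intermediate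
10 | trilithium trianion of methyl 3,5-dioxohexanoate (tris-enolate, terminal CH2 nucleophilic) | [Li+].[Li+].[Li+].C=C([O-])C=C([O-])C=C([O-])OC | intermediate
11 | methyl (E)-9-(4-{[5-hydroxy-7-methoxy-2-(4-methoxyphenyl)-4-oxo-4H-chromen-8-yl]oxy}phenyl)-3,5,7-trioxonon-8-enoate (keto form drawn; enolized in solution) | COc1ccc(-c2cc(=O)c3c(O)cc(OC)c(Oc4ccc(/C=C/C(=O)CC(=O)CC(=O)CC(=O)OC)cc4)c3o2)cc1 | intermediate
12 | (E)-3-(4-{[5-hydroxy-7-methoxy-2-(4-methoxyphenyl)-4-oxo-4H-chromen-8-yl]oxy}phenyl)-1-(2,4,6-trihydroxyphenyl)prop-2-en-1-one | COc1ccc(-c2cc(=O)c3c(O)cc(OC)c(Oc4ccc(/C=C/C(=O)c5c(O)cc(O)cc5O)cc4)c3o2)cc1 | intermediate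
13 | racemic 8-[4-(5,7-dihydroxy-4-oxo-3,4-dihydro-2H-chromen-2-yl)phenoxy]-5-hydroxy-7-methoxy-2-(4-methoxyphenyl)-4H-chromen-4-one (flavanone) | COc1ccc(-c2cc(=O)c3c(O)cc(OC)c(Oc4ccc(C5CC(=O)c6c(O)cc(O)cc6O5)cc4)c3o2)cc1 | intermediate
14 | 8-[4-(5,7-dihydroxy-4-oxo-4H-chromen-2-yl)phenoxy]-5-hydroxy-7-methoxy-2-(4-methoxyphenyl)-4H-chromen-4-one | COc1ccc(-c2cc(=O)c3c(O)cc(OC)c(Oc4ccc(-c5cc(=O)c6c(O)cc(O)cc6o5)cc4)c3o2)cc1 | target

**Step count**

Total steps: 7. Longest linear sequence: 7 steps (1 to 14); 5 and 8 enter as single purchased reagents.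

**Steps most likely to fail**

Step 5. Several processes threaten it: proton transfer from the flavone phenol and from imidazole consumes the trianion; the polyanion may add in a conjugate sense to the cinnamoyl double bond or to C2 of the flavone; and the free triketo ester may cyclize unselectively during work-up. The fallback sets out from acid 7, activated to 9 as before. The acyl group is delivered to the 6-methyl carbon of the dilithium dianion of 4-hydroxy-6-methyl-2H-pyran-2-one F1, made from the commercial pyranone with LDA in THF at −78 °C and less basic than 10. This should give 4-hydroxy-6-[(E)-4-(4-{[5-hydroxy-7-methoxy-2-(4-methoxyphenyl)-4-oxo-4H-chromen-8-yl]oxy}phenyl)-2-oxobut-3-en-1-yl]-2H-pyran-2-one F2, a stable, crystallizable lactone form of the same tetraketide. Magnesium methoxide in methanol opens the lactone of F2 to the magnesium enolate of 11, where the route is rejoined, and this closes to 12 in the same flask under the conditions of step 6.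

Step 6. Aldol closure of C2 onto C7 or lactonization to the pyranone may compete with Claisen closure; an enol oxygen may add to the styryl carbon C9 to give a dihydropyranone; or methoxide may open the pyranone of the existing flavone. The fallback takes ring A'' preformed and sets out from aldehyde 6. Claisen–Schmidt condensation (KOH, EtOH, rt) with commercial 1-[2-hydroxy-4,6-bis(methoxymethoxy)phenyl]ethanone should give (E)-1-[2-hydroxy-4,6-bis(methoxymethoxy)phenyl]-3-(4-{[5-hydroxy-7-methoxy-2-(4-methoxyphenyl)-4-oxo-4H-chromen-8-yl]oxy}phenyl)prop-2-en-1-one F3. HCl in MeOH (rt to 40 °C) then removes both methoxymethyl groups, and the route is rejoined at chalcone 12; flavanone 13 formed alongside is carried into step 7 with it.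

Step 2. Attack of persulfate on the chelated phenoxide may stay incomplete, and the quinol may be oxidized further to the 5,8-quinone and polymeric material. The fallback sets out from 1 and introduces the 8-oxygen through a halide:
- Exhaustive methylation (Me2SO4, K2CO3, acetone, reflux) gives 5,7-dimethoxy-2-(4-methoxyphenyl)-4H-chromen-4-one F4.
- Electrophilic iodination (I2, CF3CO2Ag, CH2Cl2), which goes to C8 once O5 is methylated, gives 8-iodo-5,7-dimethoxy-2-(4-methoxyphenyl)-4H-chromen-4-one F5.
- Miyaura borylation (B2pin2, Pd(dppf)Cl2, KOAc, dioxane, 90 °C) gives 5,7-dimethoxy-2-(4-methoxyphenyl)-8-(4,4,5,5-tetramethyl-1,3,2-dioxaborolan-2-yl)-4H-chromen-4-one F6.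
- Oxidation (NaBO3·4H2O, THF–H2O, rt) gives 8-hydroxy-5,7-dimethoxy-2-(4-methoxyphenyl)-4H-chromen-4-one F7.
- BCl3 (CH2Cl2, −78 → 0 °C) cleaves only the 5-methyl ether peri to the carbonyl, and the route is rejoined at quinol 4.

**Further compounds**

F1 | step 5 | dilithium dianion of 4-hydroxy-6-methyl-2H-pyran-2-one | [Li+].[Li+].[CH2-]c1cc([O-])cc(=O)o1
F2 | step 5 | 4-hydroxy-6-[(E)-4-(4-{[5-hydroxy-7-methoxy-2-(4-methoxyphenyl)-4-oxo-4H-chromen-8-yl]oxy}phenyl)-2-oxobut-3-en-1-yl]-2H-pyran-2-one | COc1ccc(-c2cc(=O)c3c(O)cc(OC)c(Oc4ccc(/C=C/C(=O)Cc5cc(O)cc(=O)o5)cc4)c3o2)cc1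
F3 | step 6 | (E)-1-[2-hydroxy-4,6-bis(methoxymethoxy)phenyl]-3-(4-{[5-hydroxy-7-methoxy-2-(4-methoxyphenyl)-4-oxo-4H-chromen-8-yl]oxy}phenyl)prop-2-en-1-one | COc1ccc(-c2cc(=O)c3c(O)cc(OC)c(Oc4ccc(/C=C/C(=O)c5c(O)cc(OCOC)cc5OCOC)cc4)c3o2)cc1
F4 | step 2 | 5,7-dimethoxy-2-(4-methoxyphenyl)-4H-chromen-4-one | COc1ccc(-c2cc(=O)c3c(OC)cc(OC)cc3o2)cc1
F5 | step 2 | 8-iodo-5,7-dimethoxy-2-(4-methoxyphenyl)-4H-chromen-4-one | COc1ccc(-c2cc(=O)c3c(OC)cc(OC)c(I)c3o2)cc1
F6 | step 2 | 5,7-dimethoxy-2-(4-methoxyphenyl)-8-(4,4,5,5-tetramethyl-1,3,2-dioxaborolan-2-yl)-4H-chromen-4-one | COc1ccc(-c2cc(=O)c3c(OC)cc(OC)c(B4OC(C)(C)C(C)(C)O4)c3o2)cc1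
F7 | step 2 | 8-hydroxy-5,7-dimethoxy-2-(4-methoxyphenyl)-4H-chromen-4-one | COc1ccc(-c2cc(=O)c3c(OC)cc(OC)c(O)c3o2)cc1
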